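**Retrosynthetic overview**

1. Irisoquin-B (3-heptadecyl-2-hydroxy-5-methoxy-1,4-benzoquinone, C24H40O4, no stereocentre) ⇐ site-selective O-methylation of 3-heptadecyl-2,5-dihydroxy-1,4-benzoquinone at the hydroxyl next to the ring CH.
2. The dihydroxyquinone ⇐ [4+2] double Claisen (oxalate) annulation of henicosane-2,3-dione (four ring carbons, CH3–CO–CO–CH2–C17H35) with dimethyl oxalate (two ring carbons). The bonds made are ring CH–C(O) and C(alkyl)–C(=O), and this step forms the only ring.
3. Enabling feature: the six-membered ring is the dienol form of a cyclohexane-1,2,4,5-tetraone. Its four oxygenated carbons are two vicinal pairs, and the two remaining carbons (the CH and the heptadecyl-bearing carbon) each lie between two carbonyl carbons. A 1,2-diketone and an oxalyl unit can therefore be joined α-carbon to acyl carbon, twice, with no redox change.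
4. Henicosane-2,3-dione ⇐ aza-enolate alkylation of the dimethylhydrazone of 3,3-dimethoxybutan-2-one (mono-protected biacetyl) with 1-bromoheptadecane, then hydrolysis.

Key step: step 3

**Route**

Step 1
Reactants: 1 3,3-dimethoxybutan-2-one; 2 1,1-dimethylhydrazine
Product: 3 (E)-2-(3,3-dimethoxybutan-2-ylidene)-1,1-dimethylhydrazine
Conditions: Me2NNH2 (3 equiv), 4 Å molecular sieves, EtOH, reflux
Reagents that add atoms: none
Why: Hydrazone formation (condensation) at the only carbonyl group; with no acid present and the water trapped the dimethyl ketal should survive, and the NMe2 group should settle anti to the quaternary ketal carbon (E).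

Step 2
Reactants: 3 (E)-2-(3,3-dimethoxybutan-2-ylidene)-1,1-dimethylhydrazine; 4 1-bromoheptadecane
Product: 7 henicosane-2,3-dione, via lithium 1-(3,3-dimethoxybut-1-en-2-yl)-2,2-dimethylhydrazin-1-ide 5 (not isolated), via (E)-2-(2,2-dimethoxyhenicosan-3-ylidene)-1,1-dimethylhydrazine 6 (not isolated)
Conditions: LiN(iPr)2 (LDA, 1.1 equiv), THF, −78 → 0 °C; 4, 0 °C → rt; then 2 M HCl, THF/H2O, rt → 40 °C
Reagents that add atoms: water, O
Why: Corey–Enders-type alkylation of a dimethylhydrazone aza-enolate (the C-methyl on the C=N carbon is the only acidic site) by SN2 on the primary bromide, followed by acid hydrolysis of the hydrazone and the dimethyl ketal, should unmask both carbonyl groups.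

Step 3
Reactants: 7 henicosane-2,3-dione; 8 dimethyl oxalate
Product: 10 3-heptadecyl-2,5-dihydroxycyclohexa-2,5-diene-1,4-dione, via methyl 2,4,5-trioxotricosanoate 9 (not isolated)
Conditions: NaOMe (3.5 equiv), 8 (1.2 equiv), THF/MeOH, 7 added slowly at 0 °C, then reflux; then 1 M HCl
Reagents that add atoms: none
Why: Proposed new method: a 1,2-diketone serves as a four-carbon bis-nucleophile in a [4+2] double Claisen (oxalate) annulation; its methyl enolate is acylated by the non-enolisable, highly electrophilic oxalate to give 9 as its sodium enolate (bond from the ring CH carbon to the carbon that later carries the methoxy group), and a second deprotonation at the CH2 that carries the chain is followed by Dieckmann-type attack on the remaining ester (bond from the alkyl-bearing carbon to the quinone carbonyl carbon), with loss of two methoxide ions. The closest known reaction types are the sodium alkoxide double Claisen condensation of dialkyl ketones with dialkyl oxalates that closes cyclopentane-1,2,4-triones and the base-mediated head-to-tail condensation of 2-oxo esters to 3,6-dialkyl-2,5-dihydroxybenzoquinones; the closure has not been shown for a 1,2-diketone with an oxalate. The six-membered ring closes in the 6-(enolendo)-exo-trig mode, and since both α-carbons of the dione are used, either order of the two acylations leads to the same ring. No stereocentre is formed. The step needs crossed Claisen condensation to win over self-aldol and benzilic-type reactions of the dione, and C- over O-acylation in the closure; slow addition of 7 to methoxide and oxalate keeps the free dione concentration low, the reversible methoxide/methanol medium returns O-acylated and aldol material, and the cyclised product is drained as its doubly deprotonated bis-vinylogous carboxylate salt, which gives the dihydroxyquinone on acidification.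

Step 4
Reactants: 10 3-heptadecyl-2,5-dihydroxycyclohexa-2,5-diene-1,4-dione
Product: 11 Irisoquin-B (3-heptadecyl-2-hydroxy-5-methoxycyclohexa-2,5-diene-1,4-dione)
Conditions: H2SO4 (cat.), MeOH, reflux, followed by TLC and stopped at the monomethyl ether
Reagents that add atoms: methanol, CO
Why: Acid-catalysed addition–elimination on a hydroxyquinone (vinylogous Fischer esterification) should occur at the vinylogous acid unit next to the ring CH, because the unit flanked by the heptadecyl chain is shielded and its methyl ether would be twisted out of conjugation; methylation at either oxygen of the unhindered unit gives the same compound after tautomerisation.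

**Compound list**

1 | 3,3-dimethoxybutan-2-one | CC(=O)C(C)(OC)OC | starting material
2 | 1,1-dimethylhydrazine | CN(C)N | starting material
3 | (E)-2-(3,3-dimethoxybutan-2-ylidene)-1,1-dimethylhydrazine | C/C(=N\N(C)C)C(C)(OC)OC | intermediate
4 | 1-bromoheptadecane | CCCCCCCCCCCCCCCCCBr | starting material
5 | lithium 1-(3,3-dimethoxybut-1-en-2-yl)-2,2-dimethylhydrazin-1-ide (lithio aza-enolate of 3) | C=C(N([Li])N(C)C)C(C)(OC)OC | intermediate
6 | (E)-2-(2,2-dimethoxyhenicosan-3-ylidene)-1,1-dimethylhydrazine | CCCCCCCCCCCCCCCCCC/C(=N\N(C)C)C(C)(OC)OC | intermediate
7 | henicosane-2,3-dione | CCCCCCCCCCCCCCCCCCC(=O)C(C)=O | intermediate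
8 | dimethyl oxalate | COC(=O)C(=O)OC | starting material
9 | methyl 2,4,5-trioxotricosanoate (present as its sodium enolate) | CCCCCCCCCCCCCCCCCCC(=O)C(=O)CC(=O)C(=O)OC | intermediate
10 | 3-heptadecyl-2,5-dihydroxycyclohexa-2,5-diene-1,4-dione | CCCCCCCCCCCCCCCCCC1=C(O)C(=O)C=C(O)C1=O | intermediate
11 | Irisoquin-B, 3-heptadecyl-2-hydroxy-5-methoxycyclohexa-2,5-diene-1,4-dione | CCCCCCCCCCCCCCCCCC1=C(O)C(=O)C=C(OC)C1=O | target

**Step count and risks**

Total step count: 4. Longest linear sequence: 4 steps (1 → 3 → 7 → 10 → 11).

Steps most likely to fail:

1. Step 3 (key step, proposed new method). Self-aldol condensation or benzilic-type rearrangement of the dione may outrun oxalylation, or the chelated enolate of the mono-oxalylated chain may fail to reach the geometry for carbon–carbon ring closure and stall or close through oxygen. The fallback uses known chemistry and replaces ring construction by functionalisation of a preformed tetraoxygenated ring; it sets out from 1-bromoheptadecane (4) and comes back at 10. Commercial 1,2,4,5-tetramethoxybenzene is lithiated between two methoxy groups (n-BuLi, TMEDA, THF, 0 °C) to (2,3,5,6-tetramethoxyphenyl)lithium F1, which is alkylated in the same flask with 4 (THF/DMPU) to give 3-heptadecyl-1,2,4,5-tetramethoxybenzene F2. Exhaustive O-demethylation (BBr3, CH2Cl2, −78 °C → rt) should give 3-heptadecylbenzene-1,2,4,5-tetrol F3, which is oxidised by air (O2, aqueous NaHCO3/MeOH, then acidification) to 10.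

2. Step 4. Site selectivity may be lost, or methylation may run on to the dimethyl ether before the diol is consumed. The fallback sets out from 10 and comes back at 11, and it moves the selectivity from ether formation to ether cleavage. Exhaustive methylation (Me2SO4, K2CO3, acetone, reflux) gives 3-heptadecyl-2,5-dimethoxycyclohexa-2,5-diene-1,4-dione F4. Mild acid hydrolysis (aqueous HClO4, THF, rt) should then cleave only the methoxy group beside the chain, which is the more labile vinylogous ester because the heptadecyl group twists it out of conjugation, to give 11.

3. Step 2. The aza-enolate may act as a base (E2 elimination of the bromide, proton transfer) instead of being alkylated, or hydrolysis of the α-keto ketal may stall while liberated hydrazine recondenses with the dione. The fallback sets out from 4 and comes back at 7; it forms the carbon–carbon bond by conjugate addition and sets the oxidation level afterwards. Compound 4 is converted (Mg, THF) into heptadecylmagnesium bromide F5, which is added in 1,4-fashion to but-3-en-2-one (CuBr·SMe2 cat., Me3SiCl, THF, −78 °C; acidic work-up) to give henicosan-2-one F6. Acid-mediated nitrosation at the internal methylene (isoamyl nitrite, HCl, Et2O) should give (E)-3-(hydroxyimino)henicosan-2-one F7, and deoximation by exchange with aqueous formaldehyde/HCl gives 7.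

**Further compounds**

F1 | step 3 | (2,3,5,6-tetramethoxyphenyl)lithium | [Li]c1c(OC)c(OC)cc(OC)c1OC
F2 | step 3 | 3-heptadecyl-1,2,4,5-tetramethoxybenzene | CCCCCCCCCCCCCCCCCc1c(OC)c(OC)cc(OC)c1OC
F3 | step 3 | 3-heptadecylbenzene-1,2,4,5-tetrol | CCCCCCCCCCCCCCCCCc1c(O)c(O)cc(O)c1O
F4 | step 4 | 3-heptadecyl-2,5-dimethoxycyclohexa-2,5-diene-1,4-dione | CCCCCCCCCCCCCCCCCC1=C(OC)C(=O)C=C(OC)C1=O
F5 | step 2 | heptadecylmagnesium bromide | CCCCCCCCCCCCCCCCC[Mg]Br
F6 | step 2 | henicosan-2-one | CCCCCCCCCCCCCCCCCCCC(C)=O
F7 | step 2 | (E)-3-(hydroxyimino)henicosan-2-one | CCCCCCCCCCCCCCCCCC/C(=N\O)C(C)=O
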